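A direct plan would make two flavan halves, join them at C8–C6' by a Suzuki coupling (biaryl A1), and dearomatise the upper phenol
with a trivalent iodine reagent so that a lactic acid (the enantiomer that gives the 8S centre) tethered to O7 closes on C8 (lactone-bridged dienone A2); methoxide would then
open the lactone, add O5' to C8a with loss of a C4 ester and exchange the C7 ether (8-hydroxy ketal enone A3), before O-methylation.
Weakest would be (a) the dearomatising lactonisation: an untested reaction that would have to set the quaternary C8 from a lactate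
centre by a conformational argument and choose para C8 over ortho C6, on material about eighteen steps old; (b) the methoxide
cascade: three unproven events in one flask, so the ketal ring closure would be left to chance; (c) the run-up: about a dozen
steps would only move protecting, leaving and auxiliary groups, and a tetra-ortho Suzuki coupling would stake both long fragments.

The new retrosynthesis cuts C4=C4a, O1–C2 and O5'–C8a in one operation: C4a is the central carbon of a masked cyclohexane-1,3-dione
(C5=O and ketal carbon C8a), C4=C4a is a Knoevenagel alkene and the ring oxygen O1 on C8a carries benzylic C2, which is the retron of a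
1,3-dione/cinnamaldehyde oxa-6π annulation, while the phenol O5' on the C8 aryl group sits over C8a for a 5-exo ketal closure.
The dione left behind is cut at C4a–C8a (Claisen) and C7–C8 (vinylic substitution) to a benzofuranone on the lower flavanol.
Ring order: lower pyran, lactone, upper carbocycle (built de novo, never an arene), then upper pyran and dihydrofuran together, last.
No biaryl coupling, phenol oxidation or tether occurs: C8 is set by a catalyst on an early enolate, C8a by ring fusion, C2 by equilibration.

Key step: step 14

Remark: the locants of the target are used throughout (upper unit O1, C2–C8a; lower flavan primed; isolated flavans carry unprimed locants in their names). Dione 22 is drawn as the diketone and is expected to exist as its enol and its O5' hemiketal.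

Step 1
Reactants: 1 wogonin (5,7-dihydroxy-8-methoxyflavone)
Product: 3 5-benzyloxy-7,8-dimethoxyflavone, via 5-hydroxy-7,8-dimethoxyflavone 2 (not isolated)
Conditions: MeI (1.0 equiv), K2CO3, DMF, rt; then BnBr (1.3 equiv), 70 °C
Reagents that add atoms: iodomethane, CI; benzyl bromide, BrCc1ccccc1
Why: Two Williamson etherifications in one flask: the 7-OH reacts at room temperature, the chelated 5-OH only on heating, and the flavone is achiral and base-stable.

Step 2
Reactants: 3 5-benzyloxy-7,8-dimethoxyflavone
Product: 5 (2S,4S)-5-benzyloxy-7,8-dimethoxyflavan-4-ol (2,4-cis), via (2S)-5-benzyloxy-7,8-dimethoxyflavanone 4 (not isolated)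
Conditions: Ru(cod)(2-methylallyl)2 (5 mol %), 1,3-bis[1-(naphthalen-1-yl)ethyl]-4,5-dihydroimidazolium tetrafluoroborate (10 mol %, the enantiomer that gives 2S), KOt-Bu (15 mol %), H2 (120 bar), toluene–hexane, 40 °C
Reagents that add atoms: none
Why: Ruthenium–NHC-catalysed asymmetric hydrogenation of flavones: the catalyst chooses the face of C2=C3 (2S), and the ketone of 4 is then reduced by axial hydrogen delivery to the 2,4-cis alcohol (4S).

Step 3
Reactants: 5 (2S,4S)-5-benzyloxy-7,8-dimethoxyflavan-4-ol
Product: 6 (2S,4R)-5-benzyloxy-7,8-dimethoxyflavan-4-yl benzoate (2,4-trans)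
Conditions: PhCO2H, PPh3, DIAD, toluene, −20 °C → rt
Reagents that add atoms: benzoic acid, OC(=O)c1ccccc1
Why: Mitsunobu inversion: SN2 displacement of the activated equatorial alcohol gives the pseudo-axial 4R ester, the standard way from cis- to trans-flavan-4-ols.

Step 4
Reactants: 6 (2S,4R)-5-benzyloxy-7,8-dimethoxyflavan-4-yl benzoate
Product: 7 (2S,4R)-5-benzyloxy-7,8-dimethoxyflavan-4-ol
Conditions: K2CO3 (cat.), MeOH–THF, rt
Reagents that add atoms: none
Why: Base-catalysed transesterification cleaves the acyl–oxygen bond, so the benzylic C4–O bond and its configuration are untouched.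

Step 5
Reactants: 7 (2S,4R)-5-benzyloxy-7,8-dimethoxyflavan-4-ol
Product: 8 (2S,4R)-5-benzyloxy-4-(tert-butyldimethylsilyloxy)-7,8-dimethoxyflavan
Conditions: TBSOTf, 2,6-lutidine, CH2Cl2, −78 → 0 °C
Reagents that add atoms: tert-butyldimethylsilyl triflate, CC(C)(C)[Si](C)(C)OS(=O)(=O)C(F)(F)F
Why: Silylation of the hindered pseudo-axial alcohol with a silyl triflate and a hindered base; the silyl ether later prevents O5'→O4' acyl migration of the lactone and is inert to the bases of steps 11 and 12.

Step 6
Reactants: 8 (2S,4R)-5-benzyloxy-4-(tert-butyldimethylsilyloxy)-7,8-dimethoxyflavan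
Product: 9 (2S,4R)-4-(tert-butyldimethylsilyloxy)-7,8-dimethoxyflavan-5-ol
Conditions: H2 (1 atm), Pd/C, EtOAc, rt
Reagents that add atoms: none
Why: Hydrogenolysis of the aryl benzyl ether in a neutral solvent is faster than cleavage of the ring C2–O and silylated C4–O bonds, and nothing unsaturated has yet been built.

Step 7
Reactants: 9 (2S,4R)-4-(tert-butyldimethylsilyloxy)-7,8-dimethoxyflavan-5-ol; 10 ethyl glyoxylate
Product: 12 3-hydroxybenzofuran-2(3H)-one fused at C5'–C6' of the flavan (lactone O5'–C8a(=O)–C8H(OH)–C6', C8 epimers), via 2-hydroxymandelate 11 (not isolated)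
Conditions: 10 (toluene solution, 1.5 equiv), Et3N (20 mol %), CH2Cl2, 0 °C → rt; then PPTS (30 mol %), toluene, 4 Å MS, 60 °C
Reagents that add atoms: none
Why: Base-catalysed Friedel–Crafts hydroxyalkylation of a phloroglucinol-type phenol through C6', its only free ring carbon, followed by mild acid lactonisation that spares the benzylic silyl ether; the C8–H centre is of no consequence because it is enolised in step 11.

Step 8
Reactants: 12 3-hydroxybenzofuranone of the lower flavan
Product: 13 3-methoxybenzofuran-2(3H)-one of the lower flavan (lactone O5'–C8a(=O)–C8H(OMe)–C6', C8 epimers)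
Conditions: MeOTf (1.5 equiv), 2,6-di-tert-butyl-4-methylpyridine (2 equiv), CH2Cl2, 0 °C → rt, argon
Reagents that add atoms: methyl triflate, COS(=O)(=O)C(F)(F)F
Why: O-Methylation of the α-hydroxy lactone with a methyl sulfonate and a hindered pyridine that cannot enolise C8, so that neither C-methylation nor oxidation of the enediol competes.

Step 9
Reactants: 14 acetyl chloride; 15 1,1-dichloroethene
Product: 17 4,4-dichlorobut-3-en-2-one, via 4,4,4-trichlorobutan-2-one 16 (not isolated)
Conditions: AlCl3 (1.0 equiv), CH2Cl2, 0 °C → rt; aqueous work-up; then Et3N (1.1 equiv), Et2O, 0 °C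
Reagents that add atoms: none
Why: Friedel–Crafts acylation of the alkene by the acylium ion and loss of HCl from the trichloro ketone, the classical entry to β,β-dichlorovinyl ketones.

Step 10
Reactants: 17 4,4-dichlorobut-3-en-2-one
Product: 18 4-chloro-4-methoxybut-3-en-2-one (E/Z mixture)
Conditions: NaOMe (1.0 equiv), MeOH, −30 → 0 °C
Reagents that add atoms: sodium methoxide, C[O-].[Na+]
Why: Addition–elimination of one methoxide at the β-carbon; the product, a vinylogous chloroformate, is much less electrophilic than 17, which stops the exchange after one chloride.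

Step 11
Reactants: 13 3-methoxybenzofuranone of the lower flavan; 18 4-chloro-4-methoxybut-3-en-2-one
Product: 19 (8S)-lactone with quaternary C8 bearing OMe and the arm C7(OMe)=C6H–C5(=O)–C4aH3 (enone E/Z mixture)
Conditions: 18 (1.5 equiv), N-(9-anthracenylmethyl)-O-allylcinchonidinium or -cinchoninium bromide (10 mol %; the pseudoenantiomer that delivers the required face), Cs2CO3 (1.5 equiv), toluene–CHCl3 (7:3), −40 °C
Reagents that add atoms: none
Why: Proposed new method: nucleophilic vinylic substitution (addition–elimination) of the aromatic benzofuranone enolate at the chlorine-bearing β-carbon of 18, with loss of chloride, creates the quaternary C8 with its methoxy enone arm in place and keeps the lactone carbon C8a distinct from C7; the chiral ammonium cation is ion-paired to the flat enolate and blocks one face, and since the lower stereocentres are five bonds away the catalyst alone should decide, both C8 epimers of 13 giving the same enolate; the closest known reactions are the phase-transfer-catalysed asymmetric vinylic substitutions of β-halo enones by β-keto esters and the asymmetric Michael additions of 3-substituted benzofuran-2(3H)-ones.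

Step 12
Reactants: 19 (8S)-lactone with methoxy enone arm
Product: 21 (6S)-6-aryl-5,6-dimethoxycyclohex-4-ene-1,3-dione (C8a=O, C4aH2, C5=O, C6H=C7(OMe), C8(OMe)Ar; Ar = (2'S,4'R)-4'-(TBSO)-5'-hydroxy-7',8'-dimethoxyflavan-6'-yl), via methyl ester phenol 20 (not isolated)
Conditions: NaOMe (4 equiv), MeOH–THF (1:1), 0 → 50 °C; AcOH, 0 °C
Reagents that add atoms: none
Why: Methanolysis of the aryl lactone and Claisen (Dieckmann-type) condensation of the methyl ketone enolate C4a on the methyl ester C8a, driven by the acidic vinylogous-acid product; reversible addition of methoxide at C7 equilibrates the enone geometry towards the isomer that can cyclise and undoes any exchange of the C7 methoxy group by the phenoxide, and because C7 is already an enol ether the two arms on C8 never become equivalent, so C8 keeps its configuration.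

Step 13
Reactants: 21 silylated dione phenol
Product: 22 (6S)-6-[(2'S,4'R)-4',5'-dihydroxy-7',8'-dimethoxyflavan-6'-yl]-5,6-dimethoxycyclohex-4-ene-1,3-dione
Conditions: TBAF, AcOH (1:1, 3 equiv), THF, 0 °C → rt
Reagents that add atoms: none
Why: Buffered fluoride desilylation breaks only the Si–O bond, so the ionisable benzylic C4'–O bond keeps its R configuration and the dione sees neither strong acid nor strong base.

Step 14
Reactants: 22 dione phenol; 23 (E)-cinnamaldehyde
Product: 26 6''-demethoxyneocalycopterone, via dienylidene dione 24 (not isolated), via 2H-pyran 25 (not isolated)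
Conditions: 23 (1.5 equiv), ethylenediammonium diacetate (20 mol %), 4 Å MS, CH2Cl2, 25 → 40 °C, argon
Reagents that add atoms: none
Why: Proposed new method: the ammonium salt turns cinnamaldehyde into its iminium ion, the acidic C4a–H of the vinylogous acid adds 1,2 and loss of the amine gives the dienylidene dione 24, whose 1-oxatriene (O=C8a–C4a=C4–C3=C2) closes by oxa-6π electrocyclisation to the 2H-pyran 25; the phenol O5' then adds to C8a and the dienol is protonated at C3, which leaves the C4=C4a enone without an α-hydrogen and so without an easy way back. The closest known reactions are the formal oxa-[3+3] annulation of cyclic 1,3-diones with enals (Knoevenagel condensation and electrocyclisation) and, for the last bond, the additions of phenols to dienones and to cyclic enol ethers that close the hemiketal ring of usnic acid hydrate or make aryl tetrahydropyranyl ethers; only their combination in one flask is new. The upper pyran closes by the 6π-electrocyclisation (O1–C2 bond) and the dihydrofuran by 5-exo-trig attack of O5' on C8a, the β-carbon of the C5 enone (or, after protonation at C3, the oxocarbenium carbon). C8a is set by the fixed C8 centre, since O5' can reach C8a only on the face that carries C6' (cis-fused five-membered ring), and C2 is set by equilibration: the electrocyclisation is reversible and scrambles C2 until the epimer with equatorial phenyl, trans to the axial anomeric O5', is drained, and the ketal can still be re-equilibrated with a trace of base through the C3 dienolate. The step needs 1,2- rather than 1,4-addition to the enal (iminium activation by a primary ammonium salt), attack through C4a rather than C6 (only C4a lies between two carbonyl groups), closure through the C8a oxygen rather than the C5 oxygen (both pyrans interconvert through 24, but only the C8a isomer is trapped by O5') and addition of O5' at C8a rather than exchange at C7 (which would have to expel methanol). Water is the only by-product, and the pentacyclic core appears for the first time as the target.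

Compound list
1 | wogonin, 5,7-dihydroxy-8-methoxyflavone | COc1c(O)cc(O)c2c1oc(cc2=O)-c1ccccc1 | starting material
2 | 5-hydroxy-7,8-dimethoxyflavone | COc1c(OC)cc(O)c2c1oc(cc2=O)-c1ccccc1 | intermediate (not isolated)
3 | 5-benzyloxy-7,8-dimethoxyflavone | COc1c(OC)cc(OCc3ccccc3)c2c1oc(cc2=O)-c1ccccc1 | intermediate
4 | (2S)-5-benzyloxy-7,8-dimethoxyflavanone | COc1cc(OCc2ccccc2)c2c(c1OC)O[C@H](c1ccccc1)CC2=O | intermediate (not isolated)
5 | (2S,4S)-5-benzyloxy-7,8-dimethoxyflavan-4-ol (cis) | COc1cc(OCc2ccccc2)c2c(c1OC)O[C@H](c1ccccc1)C[C@@H]2O | intermediate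
6 | (2S,4R)-5-benzyloxy-7,8-dimethoxyflavan-4-yl benzoate (trans) | COc1cc(OCc2ccccc2)c2c(c1OC)O[C@H](c1ccccc1)C[C@H]2OC(=O)c1ccccc1 | intermediate
7 | (2S,4R)-5-benzyloxy-7,8-dimethoxyflavan-4-ol (trans) | COc1cc(OCc2ccccc2)c2c(c1OC)O[C@H](c1ccccc1)C[C@H]2O | intermediate
8 | (2S,4R)-5-benzyloxy-4-(tert-butyldimethylsilyloxy)-7,8-dimethoxyflavan | COc1cc(OCc2ccccc2)c2c(c1OC)O[C@H](c1ccccc1)C[C@H]2O[Si](C)(C)C(C)(C)C | intermediate
9 | (2S,4R)-4-(tert-butyldimethylsilyloxy)-7,8-dimethoxyflavan-5-ol | COc1cc(O)c2c(c1OC)O[C@H](c1ccccc1)C[C@H]2O[Si](C)(C)C(C)(C)C | intermediate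
10 | ethyl glyoxylate | CCOC(=O)C=O | starting material
11 | ethyl 2-hydroxy-2-[(2S,4R)-4-(TBSO)-5-hydroxy-7,8-dimethoxyflavan-6-yl]acetate (C8 epimers) | CCOC(=O)C(O)c1c(O)c2c(c(OC)c1OC)O[C@H](c1ccccc1)C[C@H]2O[Si](C)(C)C(C)(C)C | intermediate (not isolated)
12 | 3-hydroxybenzofuran-2(3H)-one fused at C5'–C6' of the (2'S,4'R)-4'-(TBSO)-7',8'-dimethoxyflavan (C8 epimers) | O=C1Oc2c3c(c(OC)c(OC)c2C1O)O[C@H](c1ccccc1)C[C@H]3O[Si](C)(C)C(C)(C)C | intermediate
13 | 3-methoxybenzofuran-2(3H)-one fused at C5'–C6' of the same flavan (C8 epimers) | O=C1Oc2c3c(c(OC)c(OC)c2C1OC)O[C@H](c1ccccc1)C[C@H]3O[Si](C)(C)C(C)(C)C | intermediate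
14 | acetyl chloride | CC(=O)Cl | starting material
15 | 1,1-dichloroethene | C=C(Cl)Cl | starting material
16 | 4,4,4-trichlorobutan-2-one | CC(=O)CC(Cl)(Cl)Cl | intermediate (not isolated)
17 | 4,4-dichlorobut-3-en-2-one | CC(=O)C=C(Cl)Cl | intermediate
18 | 4-chloro-4-methoxybut-3-en-2-one (E/Z) | CC(=O)C=C(Cl)OC | intermediate
19 | (8S)-3-methoxy-3-(1-methoxy-3-oxobut-1-enyl)benzofuran-2(3H)-one fused to the flavan (4'-OTBS; enone E/Z) | CC(=O)C=C(OC)[C@]1(OC)C(=O)Oc2c3c(c(OC)c(OC)c21)O[C@H](c1ccccc1)C[C@H]3O[Si](C)(C)C(C)(C)C | intermediate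
20 | methyl (S)-2-aryl-2,3-dimethoxy-5-oxohex-3-enoate, aryl = (2'S,4'R)-4'-(TBSO)-5'-hydroxy-7',8'-dimethoxyflavan-6'-yl | CC(=O)C=C(OC)[C@](OC)(C(=O)OC)c1c(O)c2c(c(OC)c1OC)O[C@H](c1ccccc1)C[C@H]2O[Si](C)(C)C(C)(C)C | intermediate (not isolated)
21 | (6S)-6-aryl-5,6-dimethoxycyclohex-4-ene-1,3-dione, aryl as in 20 (4'-OTBS, 5'-OH) | COC1=CC(=O)CC(=O)[C@]1(OC)c1c(O)c2c(c(OC)c1OC)O[C@H](c1ccccc1)C[C@H]2O[Si](C)(C)C(C)(C)C | intermediate
22 | (6S)-6-[(2'S,4'R)-4',5'-dihydroxy-7',8'-dimethoxyflavan-6'-yl]-5,6-dimethoxycyclohex-4-ene-1,3-dione | COC1=CC(=O)CC(=O)[C@]1(OC)c1c(O)c2c(c(OC)c1OC)O[C@H](c1ccccc1)C[C@H]2O | intermediate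
23 | (E)-cinnamaldehyde | O=C/C=C/c1ccccc1 | starting material
24 | 2-(3-phenylallylidene) derivative of 22 at C4a (1-oxatriene) | COC1=CC(=O)C(=C/C=C/c2ccccc2)C(=O)[C@]1(OC)c1c(O)c2c(c(OC)c1OC)O[C@H](c1ccccc1)C[C@H]2O | intermediate (not isolated)
25 | 2H-pyran: 7,8-dimethoxy-2-phenyl-8-aryl-2H-chromen-5(8H)-one with free 5'-OH (C2 epimers, 8S) | COC1=CC(=O)C2=C(OC(c3ccccc3)C=C2)[C@]1(OC)c1c(O)c2c(c(OC)c1OC)O[C@H](c1ccccc1)C[C@H]2O | intermediate (not isolated)
26 | 6''-demethoxyneocalycopterone (2S,8S,8aS,2'S,4'R) | COC1=CC(=O)C2=CC[C@@H](c3ccccc3)O[C@]23Oc2c4c(c(OC)c(OC)c2[C@]13OC)O[C@H](c1ccccc1)C[C@H]4O | target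

Total step count: 14 (12 on the main line, 2 for reagent 18). Longest linear sequence: 12 steps (steps 1–8 and 11–14).

Steps most likely to fail

Step 11 (proposed new method). The chiral ammonium salt may give poor facial selectivity at C8, or the enolate may attack through oxygen. Fallback: 13 and 18 would be combined with tetrabutylammonium bromide and Cs2CO3 without any chiral catalyst. This known achiral substitution should give 19 together with its C8 epimer F1. The two are diastereomers, because the lower flavan is enantiopure, and would be separated by chromatography or crystallisation. The route continues from 19 at the cost of the material that ends up as F1.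

Step 14 (proposed new method). The dione may add 1,4 to the enal, the sequence may stop at the pyran without ketal closure, or C2 may stay mixed. Fallback with known reactions, separating C–C bond formation from ketal closure: 22 would be heated in EtOAc at 60 °C with the preformed iminium salt 1-(3-phenylallylidene)piperidinium acetate F2 (from cinnamaldehyde, piperidine and Ac2O). This enforces 1,2-addition and should give the 2H-pyran 25, which would be isolated. 25 would then be closed with PPTS in CH2Cl2 (acid-catalysed addition of a phenol to a cyclic enol ether). If the C2 epimers are mixed, they would be equilibrated with a catalytic amount of DBU through the C3 dienolate. The fallback returns to the route at 26.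

Step 12. The free phenoxide may exchange the C7 methoxy group and close a benzofuran enol ether instead, or the Claisen ring closure may be slow at the hindered ester. Fallback that keeps the phenol masked during ring closure: 19 would be opened with MeOH and catalytic K2CO3 at 0 °C to the methyl ester phenol 20, which would be isolated. 20 would be benzylated (BnBr, K2CO3, DMF) to the benzyl ether F3. F3 would be cyclised with NaOMe in MeOH–THF to the O-benzyl dione F4, with no phenoxide present. Hydrogenolysis (H2, Pd/C, EtOAc) would then return to the route at 21.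

Further compounds
F1 | step 11 | (8R)-epimer of lactone 19 | CC(=O)C=C(OC)[C@@]1(OC)C(=O)Oc2c3c(c(OC)c(OC)c21)O[C@H](c1ccccc1)C[C@H]3O[Si](C)(C)C(C)(C)C
F2 | step 14 | 1-[(E)-3-phenylallylidene]piperidinium acetate | C1CC[N+](=C/C=C/c2ccccc2)CC1.CC(=O)[O-]
F3 | step 12 | 5'-O-benzyl ether of methyl ester 20 | CC(=O)C=C(OC)[C@](OC)(C(=O)OC)c1c(OCc3ccccc3)c2c(c(OC)c1OC)O[C@H](c1ccccc1)C[C@H]2O[Si](C)(C)C(C)(C)C
F4 | step 12 | 5'-O-benzyl ether of dione 21 | COC1=CC(=O)CC(=O)[C@]1(OC)c1c(OCc3ccccc3)c2c(c(OC)c1OC)O[C@H](c1ccccc1)C[C@H]2O[Si](C)(C)C(C)(C)C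
A1 | direct plan | C8–C6' biaryl of two flavans (O5 benzyl, C4 pivalate, O7 lactate benzyl ester; O5' and O4' silylated; the SMILES of A1 and A2 omit the configuration of the lactate) | CC(Oc1cc(OCc3ccccc3)c2c(c1-c5c(O[Si](C)(C)C(C)(C)C)c6c(c(OC)c5OC)O[C@H](c7ccccc7)C[C@H]6O[Si](C)(C)C(C)(C)C)O[C@H](c1ccccc1)C[C@@H]2OC(=O)C(C)(C)C)C(=O)OCc1ccccc1
A2 | direct plan | (8S)-lactone-bridged 8-aryl chromandienone | CC1OC2=CC(=O)C3=C(O[C@H](c4ccccc4)C[C@@H]3OC(=O)C(C)(C)C)[C@]2(OC1=O)c1c(OC(C)=O)c2c(c(OC)c1OC)O[C@H](c1ccccc1)C[C@H]2O[Si](C)(C)C(C)(C)C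
A3 | direct plan | pentacyclic 8-hydroxy-7-methoxy ketal enone with 4'-O-silyl group | COC1=CC(=O)C2=CC[C@@H](c3ccccc3)O[C@]23Oc2c4c(c(OC)c(OC)c2[C@]13O)O[C@H](c1ccccc1)C[C@H]4O[Si](C)(C)C(C)(C)C
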